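The numbers in the tables were generated by integration for an exercise, and the scatter is random.

Early times went unread: by the first reading at 6.4 min, the theta flask already held 0.0563 M of Q, 37.5 % of its E charge, so any order at the outset had to be inferred.

| flask | E | Z | time |
|---|---|---|---|
| theta | 0.150 M | 0.165 M |  |
| epsilon | 0.0600 M | 0.0750 M |  |
| alpha | 0.220 M | 0.165 M |  |
| delta | 0.0500 M | 0.0540 M | 45 min |

| run | time / min | [Q] / M |
|---|---|---|
| theta run | 6.4 | 0.0563 |
| theta run | 13 | 0.0627 |
| theta run | 19 | 0.0651 |
| theta run | 26 | 0.0663 |
| theta run | 32 | 0.0671 |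
| theta run | 39 | 0.0678 |
| theta run | 45 | 0.0679 |
| epsilon run | 6.4 | 0.0187 |
| epsilon run | 13 | 0.0234 |
| epsilon run | 19 | 0.0244 |
| epsilon run | 26 | 0.0258 |
| epsilon run | 32 | 0.0266 |
| epsilon run | 39 | 0.0274 |
| epsilon run | 45 | 0.0278 |
| alpha run | 6.4 | 0.0704 |
| alpha run | 13 | 0.0777 |
| alpha run | 19 | 0.0800 |
| alpha run | 26 | 0.0806 |
| alpha run | 32 | 0.0818 |
| alpha run | 39 | 0.0826 |
| alpha run | 45 | 0.0825 |

(scatter of a reading: 4 × 10⁻⁴ M)

- reaction order in [Z] at the outset, round the charge of the theta run, defined at two percent of the E turned into Q
- reaction order in [E] at the outset, round the charge of the theta run, defined at two percent of the E turned into Q (one fixed amount of Q, the same in the runs compared)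
- Q in the delta run at 45 min, as a share of the E charged

- Overall: E + Z -> Q.
- Constant volume, constant temperature.
- "The second partner" is Z.
- An order is taken over about fifteen percent of the charge, up and down.

For the delta flask I froze one thing, the ratio cZ/cE, which at 1.08 lay close to theta's 1.10. My measure was the charge-time (a reduced time), the starting cE multiplied by the clock: 135 M·s for delta at 45 min. If every step takes two partners, flasks with one cZ/cE reach one share of E at one charge-time. The theta flask reaches 135 M·s at 15.0 min. A straight line between its readings at 13 min and 19 min gave 0.0635 M there, which is 42.3 % of theta's E.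

The forecast gave order 1 in cZ and order 1 in cE round the theta charge; it gave 42 % for the delta flask, on the grounds that “Delta has nearly theta's ratio at one third of the concentration”.

The delta flask gave 42.2 % at 45 min, and round the theta charge the orders came to 1.0 in cZ and 1.1 in cE.

    E + Z → Q (1.758 /M/min)
    E + Z → L (0.2520 /M/min)
    2 E → Lx (0.5730 /M/min)
    2 Z → Zu (1.356 /M/min)

The conversion of two Z into Zu moves the readings by 69 scatter units, root mean square. At 135 M·s, delta's share lay 0.16 percentage points from my theta reading. The epsilon flask, with cZ/cE at 1.25, reaches 135 M·s at 37.5 min, and its next reading, at 39 min, stood above delta's, at 45.7 % of its E charge.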